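**Retrosynthetic overview**

1. The target is epiafzelechin-(4β→6)-epigallocatechin 3,3'-di-O-gallate (flavan numbering; upper unit rings A/C/B, lower unit rings D/F/E). The last cuts are global hydrogenolysis, then the C4(ring C)–C6(ring D) bond by Friedel–Crafts coupling of the 6,8-dibromo-capped 4-alkoxy upper unit 16 with the 8-bromo lower unit 30, then both gallate esters in one double esterification.
2. Key cut: O1–C8a of ring F. The open-chain syn fluoroarene alcohol 23 is closed by an aryne relay (lithiation of C8–H, loss of LiF, attack of the C2 alkoxide on C8a, bromination of the C8 carbanion). C2–O is never broken, so syn becomes 2,3-cis, and the bromine left on C8 is the blocking group that later forces the coupling to C6.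
3. Enabling feature: in ring D, C8a lies between the chain-bearing C4a and the one unsubstituted carbon C8, which itself sits next to the C7 oxygen. With F on C8a, C8–H is the most acidic arene C–H; the C8/C8a aryne is polarised by the C7 oxygen for attack at C8a; and the C2 oxygen reaches C8a through C3–C4–C4a as a six-membered ring.
4. Both syn alcohols (10 and 23) come from chelation-controlled aryl Grignard additions to (R)-α-alkoxy aldehydes, and both aldehydes derive from one hydroxy ester 6 (lithiated 1,3-bis(benzyloxy)-5-fluorobenzene plus methyl (R)-glycidate).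
5. Ring order: rings A, D, B and E are bought as arenes; ring C is closed first (step 6, same closure with a proton quench), then ring F (step 14), then the interflavan bond joins the two halves.

Key step: step 14

Remark: flavan numbering (O1, C2, C3, C4, C4a, C5–C8, C8a) is also used for the open-chain precursors. 5-Bromobenzene-1,2,3-triol, methyl (2R)-oxirane-2-carboxylate, [4-(benzyloxy)phenyl]magnesium bromide (THF solution) and 3,4,5-tris(benzyloxy)benzoic acid are taken as catalogue compounds.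

**Route**

Step 1
Reactants: 1 1,3,5-trifluorobenzene
Product: 2 1,3-bis(benzyloxy)-5-fluorobenzene
Conditions: BnOH (2.1 equiv), NaH, NMP, 0 → 100 °C
Reagents that add atoms: benzyl alcohol, OCc1ccccc1
Why: Double nucleophilic aromatic substitution of fluoride by benzyl oxide, each fluorine being activated by the two meta fluorines; after two substitutions the ring is too electron-rich for a third, so the monofluoride should be the end point.

Step 2
Reactants: 2 1,3-bis(benzyloxy)-5-fluorobenzene; 3 methyl (2R)-oxirane-2-carboxylate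
Product: 6 methyl (2R)-3-[2,4-bis(benzyloxy)-6-fluorophenyl]-2-hydroxypropanoate, via aryllithium 4 (not isolated), via arylmagnesium bromide 5 (not isolated)
Conditions: n-BuLi, THF, −78 °C; MgBr2·OEt2, −78 → −40 °C; CuI (10 mol%), then 3, −40 → −20 °C; aq NH4Cl
Reagents that add atoms: none
Why: Ortho-lithiation at the C–H flanked by F and OBn (the two such positions are equivalent), transmetalation to magnesium and copper-catalysed SN2 opening of the epoxide at its unsubstituted carbon should give the α-hydroxy ester; the stereocentre of 3 is not touched and stays (R).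

Step 3
Reactants: 6 methyl (2R)-3-[2,4-bis(benzyloxy)-6-fluorophenyl]-2-hydroxypropanoate
Product: 7 methyl (2R)-2-(benzyloxy)-3-[2,4-bis(benzyloxy)-6-fluorophenyl]propanoate
Conditions: BnBr, Ag2O, Et2O, rt, dark
Reagents that add atoms: benzyl bromide, BrCc1ccccc1
Why: Silver-oxide-mediated Williamson-type O-benzylation of an α-hydroxy ester, mild enough not to epimerise the α-centre.

Step 4
Reactants: 7 methyl (2R)-2-(benzyloxy)-3-[2,4-bis(benzyloxy)-6-fluorophenyl]propanoate
Product: 8 (2R)-2-(benzyloxy)-3-[2,4-bis(benzyloxy)-6-fluorophenyl]propanal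
Conditions: i-Bu2AlH, CH2Cl2, −78 °C; aq Rochelle salt
Reagents that add atoms: none
Why: Partial reduction of an α-alkoxy ester, in which the chelated tetrahedral aluminium hemiacetal survives at −78 °C and releases the aldehyde only on work-up, without over-reduction or epimerisation.

Step 5
Reactants: 8 (2R)-2-(benzyloxy)-3-[2,4-bis(benzyloxy)-6-fluorophenyl]propanal; 9 [4-(benzyloxy)phenyl]magnesium bromide
Product: 10 (1R,2R)-2-(benzyloxy)-1-[4-(benzyloxy)phenyl]-3-[2,4-bis(benzyloxy)-6-fluorophenyl]propan-1-ol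
Conditions: 8, MgBr2·OEt2, CH2Cl2, −78 °C; then 9 (THF solution), −78 °C; aq NH4Cl
Reagents that add atoms: none
Why: Chelation-controlled Grignard addition: magnesium bridges the aldehyde oxygen and the α-benzyloxy oxygen, the aryl group adds to the less hindered face of the five-membered chelate and should set C1 as (R), giving the syn alcohol.

Step 6
Reactants: 10 (1R,2R)-2-(benzyloxy)-1-[4-(benzyloxy)phenyl]-3-[2,4-bis(benzyloxy)-6-fluorophenyl]propan-1-ol
Product: 14 (2R,3R)-3,5,7-tris(benzyloxy)-2-[4-(benzyloxy)phenyl]-3,4-dihydro-2H-chromene, via C8-lithiated lithium alkoxide 11 (not isolated), via aryne lithium alkoxide 12 (not isolated), via 8-lithioflavan 13 (not isolated)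
Conditions: n-BuLi (2.1 equiv), THF (0.02 M), −78 °C; warm to −20 °C; MeOH, −78 °C
Reagents that add atoms: none
Why: The same anionic aryne cyclisation as in the key step, ended here by protonation: lithiation of C8–H next to fluorine, loss of LiF and addition of the C2 alkoxide to C8a close ring C without touching C2 or C3, so the syn alcohol should give the 2,3-cis (2R,3R) flavan.

Step 7
Reactants: 14 (2R,3R)-3,5,7-tris(benzyloxy)-2-[4-(benzyloxy)phenyl]-3,4-dihydro-2H-chromene
Product: 15 (2R,3R,4S)-3,5,7-tris(benzyloxy)-2-[4-(benzyloxy)phenyl]-4-(2-ethoxyethoxy)-3,4-dihydro-2H-chromene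
Conditions: DDQ, 2-ethoxyethanol, CH2Cl2, rt
Reagents that add atoms: 2-ethoxyethanol, CCOCCO
Why: DDQ-mediated benzylic oxidation (hydride abstraction at C4, activated by the ortho and para oxygens of ring A) with capture of the cation by the alcohol on the face opposite to the 3-benzyloxy and 2-aryl groups, which should give the 3,4-trans (4β) ether.

Step 8
Reactants: 15 (2R,3R,4S)-3,5,7-tris(benzyloxy)-2-[4-(benzyloxy)phenyl]-4-(2-ethoxyethoxy)-3,4-dihydro-2H-chromene
Product: 16 (2R,3R,4S)-3,5,7-tris(benzyloxy)-2-[4-(benzyloxy)phenyl]-6,8-dibromo-4-(2-ethoxyethoxy)-3,4-dihydro-2H-chromene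
Conditions: NBS (2.1 equiv), CH2Cl2, −78 → 0 °C
Reagents that add atoms: N-bromosuccinimide, O=C1CCC(=O)N1Br
Why: Electrophilic aromatic bromination of the phloroglucinol-type ring A at its only two free positions C6 and C8, which caps the electrophile against self-condensation in step 17.

Step 9
Reactants: 17 5-bromobenzene-1,2,3-triol
Product: 18 6-bromo-2,2-diphenyl-1,3-benzodioxol-4-ol
Conditions: Ph2CCl2, diphenyl ether, 170 °C
Reagents that add atoms: dichlorodiphenylmethane, ClC(Cl)(c1ccccc1)c1ccccc1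
Why: Ketal formation between two vicinal phenols and the geminal dichloride; the two possible vicinal pairs are equivalent by symmetry, so exactly one phenol (the future 3'-OH of ring E) is left free.

Step 10
Reactants: 18 6-bromo-2,2-diphenyl-1,3-benzodioxol-4-ol
Product: 19 6-bromo-4-(methoxymethoxy)-2,2-diphenyl-1,3-benzodioxole
Conditions: MOMCl, i-Pr2NEt, CH2Cl2, 0 °C → rt
Reagents that add atoms: chloromethyl methyl ether, COCCl
Why: O-alkylation of the remaining phenol to a methoxymethyl acetal, which tolerates the organometallic steps and can later be removed without acid.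

Step 11
Reactants: 6 methyl (2R)-3-[2,4-bis(benzyloxy)-6-fluorophenyl]-2-hydroxypropanoate
Product: 20 methyl (2R)-3-[2,4-bis(benzyloxy)-6-fluorophenyl]-2-(methoxymethoxy)propanoate
Conditions: MOMCl, i-Pr2NEt, n-Bu4NI (cat.), CH2Cl2, 0 °C → rt
Reagents that add atoms: chloromethyl methyl ether, COCCl
Why: Amine-base O-alkylation of the α-hydroxy ester, which does not epimerise the α-centre and installs the chelating, base-stable group needed in steps 13 and 14.

Step 12
Reactants: 20 methyl (2R)-3-[2,4-bis(benzyloxy)-6-fluorophenyl]-2-(methoxymethoxy)propanoate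
Product: 21 (2R)-3-[2,4-bis(benzyloxy)-6-fluorophenyl]-2-(methoxymethoxy)propanal
Conditions: i-Bu2AlH, CH2Cl2, −78 °C; aq Rochelle salt
Reagents that add atoms: none
Why: Partial ester reduction through a chelated tetrahedral aluminium intermediate that is stable at −78 °C, as in step 4.

Step 13
Reactants: 21 (2R)-3-[2,4-bis(benzyloxy)-6-fluorophenyl]-2-(methoxymethoxy)propanal; 19 6-bromo-4-(methoxymethoxy)-2,2-diphenyl-1,3-benzodioxole
Product: 23 (1R,2R)-3-[2,4-bis(benzyloxy)-6-fluorophenyl]-2-(methoxymethoxy)-1-[7-(methoxymethoxy)-2,2-diphenyl-1,3-benzodioxol-5-yl]propan-1-ol, via arylmagnesium bromide 22 (not isolated)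
Conditions: 19, Mg, LiCl, THF, rt; then added to 21, MgBr2·OEt2, CH2Cl2, −78 °C; aq NH4Cl
Reagents that add atoms: none
Why: Magnesium insertion into the aryl bromide, then chelation-controlled Grignard addition (magnesium bridging C=O and the α-methoxymethoxy oxygen) to the less hindered face of the aldehyde, which should set C1 as (R), give the syn alcohol and introduce ring E.

Step 14
Reactants: 23 (1R,2R)-3-[2,4-bis(benzyloxy)-6-fluorophenyl]-2-(methoxymethoxy)-1-[7-(methoxymethoxy)-2,2-diphenyl-1,3-benzodioxol-5-yl]propan-1-ol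
Product: 27 (2R,3R)-5,7-bis(benzyloxy)-8-bromo-3-(methoxymethoxy)-2-[7-(methoxymethoxy)-2,2-diphenyl-1,3-benzodioxol-5-yl]-3,4-dihydro-2H-chromene, via C8-lithiated lithium alkoxide 24 (not isolated), via aryne lithium alkoxide 25 (not isolated), via 8-lithioflavan 26 (not isolated)
Conditions: n-BuLi (2.1 equiv), THF (0.02 M), −78 °C; warm to −30 °C; cool to −78 °C, BrCl2C–CCl2Br
Reagents that add atoms: 1,2-dibromo-1,1,2,2-tetrachloroethane, BrC(Cl)(Cl)C(Cl)(Cl)Br
Why: Mechanism: the first equivalent of n-BuLi forms the C2 lithium alkoxide and the second lithiates C8–H of ring D, the only arene C–H flanked by F and OBn (the same site type as in step 2); on warming LiF is lost to give the C8/C8a aryne, the alkoxide adds to C8a, and the C8 aryllithium that results is brominated. The closest known reaction types are the intramolecular etherification of arynes by tethered alkoxides to give chromans and the anionic benzyne cyclisation with electrophilic trapping of the new aryllithium. Ring F closes by 6-exo attack of the alkoxide on aryne carbon C8a: the tether C4a–C4–C3–C2 cannot reach C8, and the 7-OBn group polarises the aryne so that the nucleophile adds to the distal carbon C8a and the carbanion sits next to oxygen at C8. No stereocentre is formed; C2 and C3 are carried over unchanged because the C2–O bond is never broken, so the syn (1R,2R) alcohol becomes the 2,3-cis (2R,3R) flavan. The step needs three selectivities: the site of the second lithiation (secured by the F/OBn flanking at −78 °C, where ether- or alkoxide-directed lithiation of ring E and of the OBn/OBn-flanked C6–H is slow), six- over five-membered closure (anionic alkoxide against the neutral C3 acetal oxygen), and intramolecular over intermolecular aryne capture (high dilution).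

Step 15
Reactants: 27 (2R,3R)-5,7-bis(benzyloxy)-8-bromo-3-(methoxymethoxy)-2-[7-(methoxymethoxy)-2,2-diphenyl-1,3-benzodioxol-5-yl]-3,4-dihydro-2H-chromene
Product: 28 (2R,3R)-5,7-bis(benzyloxy)-8-bromo-2-(7-hydroxy-2,2-diphenyl-1,3-benzodioxol-5-yl)-3,4-dihydro-2H-chromen-3-ol
Conditions: TMSOTf, 2,2'-bipyridyl, CH2Cl2, 0 °C → rt; then H2O
Reagents that add atoms: none
Why: Lewis-acid activation of the two methoxymethyl acetals by TMSOTf buffered with 2,2'-bipyridyl, followed by hydrolysis of the silyl ether and pyridinium intermediates, should free the 3-OH and 3'-OH under non-protic conditions that the diaryl ketal, the benzyl ethers and the aryl bromide tolerate.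

Step 16
Reactants: 28 (2R,3R)-5,7-bis(benzyloxy)-8-bromo-2-(7-hydroxy-2,2-diphenyl-1,3-benzodioxol-5-yl)-3,4-dihydro-2H-chromen-3-ol; 29 3,4,5-tris(benzyloxy)benzoic acid
Product: 30 (2R,3R)-5,7-bis(benzyloxy)-8-bromo-2-{2,2-diphenyl-7-[3,4,5-tris(benzyloxy)benzoyloxy]-1,3-benzodioxol-5-yl}-3,4-dihydro-2H-chromen-3-yl 3,4,5-tris(benzyloxy)benzoate
Conditions: 29 (3 equiv), DCC, DMAP, CH2Cl2, rt
Reagents that add atoms: none
Why: Steglich esterification of the only two free hydroxyls, the secondary 3-OH and the phenolic 3'-OH, places both galloyl groups in one operation.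

Step 17
Reactants: 30 (2R,3R)-5,7-bis(benzyloxy)-8-bromo-2-{2,2-diphenyl-7-[3,4,5-tris(benzyloxy)benzoyloxy]-1,3-benzodioxol-5-yl}-3,4-dihydro-2H-chromen-3-yl 3,4,5-tris(benzyloxy)benzoate; 16 (2R,3R,4S)-3,5,7-tris(benzyloxy)-2-[4-(benzyloxy)phenyl]-6,8-dibromo-4-(2-ethoxyethoxy)-3,4-dihydro-2H-chromene
Product: 31 (2R,3R)-5,7-bis(benzyloxy)-8-bromo-6-{(2R,3R,4S)-3,5,7-tris(benzyloxy)-2-[4-(benzyloxy)phenyl]-6,8-dibromo-3,4-dihydro-2H-chromen-4-yl}-2-{2,2-diphenyl-7-[3,4,5-tris(benzyloxy)benzoyloxy]-1,3-benzodioxol-5-yl}-3,4-dihydro-2H-chromen-3-yl 3,4,5-tris(benzyloxy)benzoate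
Conditions: 16 (1.2 equiv), TMSOTf (0.3 equiv), 4 Å MS, CH2Cl2, −78 → −30 °C; Et3N quench
Reagents that add atoms: none
Why: Lewis-acid-promoted Friedel–Crafts alkylation: TMSOTf ionises the C4 ether of 16 to a benzylic cation stabilised by ring A, which attacks C6, the only free position of ring D in 30 (C8 is blocked by bromine); attack anti to the 3-benzyloxy and 2-aryl groups should set the new C4 centre as 4β (3,4-trans, 4S), and neither the doubly brominated ring A of 16 nor the product can react further.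

Step 18
Reactants: 31 protected dimer (name as in step 17)
Product: 32 epiafzelechin-(4β→6)-epigallocatechin 3,3'-di-O-gallate, (2R,3R)-5,7-dihydroxy-6-[(2R,3R,4S)-3,5,7-trihydroxy-2-(4-hydroxyphenyl)-3,4-dihydro-2H-chromen-4-yl]-2-[3,4-dihydroxy-5-(3,4,5-trihydroxybenzoyloxy)phenyl]-3,4-dihydro-2H-chromen-3-yl 3,4,5-trihydroxybenzoate
Conditions: H2 (1 atm), Pd(OH)2/C, NaOAc, THF/MeOH/H2O, rt
Reagents that add atoms: none
Why: Catalytic hydrogenolysis should remove the twelve benzyl ethers, the diphenylmethylene ketal and the three aryl bromides in one operation while the two esters and all stereocentres stay untouched, with NaOAc buffering the HBr.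

**Compound list**

1 | 1,3,5-trifluorobenzene | Fc1cc(F)cc(F)c1 | starting material
2 | 1,3-bis(benzyloxy)-5-fluorobenzene | Fc1cc(OCc2ccccc2)cc(OCc2ccccc2)c1 | intermediate
3 | methyl (2R)-oxirane-2-carboxylate | COC(=O)[C@H]1CO1 | starting material
4 | [2,4-bis(benzyloxy)-6-fluorophenyl]lithium | [Li]c1c(F)cc(OCc2ccccc2)cc1OCc1ccccc1 | intermediate
5 | [2,4-bis(benzyloxy)-6-fluorophenyl]magnesium bromide | Br[Mg]c1c(F)cc(OCc2ccccc2)cc1OCc1ccccc1 | intermediate
6 | methyl (2R)-3-[2,4-bis(benzyloxy)-6-fluorophenyl]-2-hydroxypropanoate | COC(=O)[C@H](O)Cc1c(F)cc(OCc2ccccc2)cc1OCc1ccccc1 | intermediate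
7 | methyl (2R)-2-(benzyloxy)-3-[2,4-bis(benzyloxy)-6-fluorophenyl]propanoate | COC(=O)[C@H](OCc1ccccc1)Cc1c(F)cc(OCc2ccccc2)cc1OCc1ccccc1 | intermediate
8 | (2R)-2-(benzyloxy)-3-[2,4-bis(benzyloxy)-6-fluorophenyl]propanal | O=C[C@H](OCc1ccccc1)Cc1c(F)cc(OCc2ccccc2)cc1OCc1ccccc1 | intermediate
9 | [4-(benzyloxy)phenyl]magnesium bromide | Br[Mg]c1ccc(OCc2ccccc2)cc1 | starting material
10 | (1R,2R)-2-(benzyloxy)-1-[4-(benzyloxy)phenyl]-3-[2,4-bis(benzyloxy)-6-fluorophenyl]propan-1-ol (syn) | O[C@H](c1ccc(OCc2ccccc2)cc1)[C@H](OCc1ccccc1)Cc1c(F)cc(OCc2ccccc2)cc1OCc1ccccc1 | intermediate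
11 | lithium alkoxide of 10, lithiated at the arene carbon between F and OBn (future C8) | [Li]O[C@H](c1ccc(OCc2ccccc2)cc1)[C@H](OCc1ccccc1)Cc1c(F)c([Li])c(OCc2ccccc2)cc1OCc1ccccc1 | intermediate
12 | aryne (triple bond between future C8 and C8a) carrying the lithium alkoxide chain of 10 | [Li]O[C@H](c1ccc(OCc2ccccc2)cc1)[C@H](OCc1ccccc1)CC1=C(OCc2ccccc2)C=C(OCc2ccccc2)C#C1 | intermediate
13 | 8-lithio derivative of 14 | C(Oc1ccc(cc1)[C@H]1Oc2c([Li])c(OCc3ccccc3)cc(OCc3ccccc3)c2C[C@H]1OCc1ccccc1)c1ccccc1 | intermediate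
14 | (2R,3R)-3,5,7-tris(benzyloxy)-2-[4-(benzyloxy)phenyl]-3,4-dihydro-2H-chromene (tetra-O-benzylepiafzelechin) | C(Oc1ccc(cc1)[C@H]1Oc2cc(OCc3ccccc3)cc(OCc3ccccc3)c2C[C@H]1OCc1ccccc1)c1ccccc1 | intermediate
15 | (2R,3R,4S)-3,5,7-tris(benzyloxy)-2-[4-(benzyloxy)phenyl]-4-(2-ethoxyethoxy)-3,4-dihydro-2H-chromene (4β ether) | CCOCCO[C@H]1c2c(OCc3ccccc3)cc(OCc3ccccc3)cc2O[C@H](c2ccc(OCc3ccccc3)cc2)[C@@H]1OCc1ccccc1 | intermediate
16 | (2R,3R,4S)-3,5,7-tris(benzyloxy)-2-[4-(benzyloxy)phenyl]-6,8-dibromo-4-(2-ethoxyethoxy)-3,4-dihydro-2H-chromene | CCOCCO[C@H]1c2c(OCc3ccccc3)c(Br)c(OCc3ccccc3)c(Br)c2O[C@H](c2ccc(OCc3ccccc3)cc2)[C@@H]1OCc1ccccc1 | intermediate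
17 | 5-bromobenzene-1,2,3-triol | Oc1cc(Br)cc(O)c1O | starting material
18 | 6-bromo-2,2-diphenyl-1,3-benzodioxol-4-ol | Oc1cc(Br)cc2OC(c3ccccc3)(c3ccccc3)Oc12 | intermediate
19 | 6-bromo-4-(methoxymethoxy)-2,2-diphenyl-1,3-benzodioxole | COCOc1cc(Br)cc2OC(c3ccccc3)(c3ccccc3)Oc12 | intermediate
20 | methyl (2R)-3-[2,4-bis(benzyloxy)-6-fluorophenyl]-2-(methoxymethoxy)propanoate | COC(=O)[C@H](OCOC)Cc1c(F)cc(OCc2ccccc2)cc1OCc1ccccc1 | intermediate
21 | (2R)-3-[2,4-bis(benzyloxy)-6-fluorophenyl]-2-(methoxymethoxy)propanal | O=C[C@H](OCOC)Cc1c(F)cc(OCc2ccccc2)cc1OCc1ccccc1 | intermediate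
22 | [7-(methoxymethoxy)-2,2-diphenyl-1,3-benzodioxol-5-yl]magnesium bromide | COCOc1cc([Mg]Br)cc2OC(c3ccccc3)(c3ccccc3)Oc12 | intermediate
23 | (1R,2R)-3-[2,4-bis(benzyloxy)-6-fluorophenyl]-2-(methoxymethoxy)-1-[7-(methoxymethoxy)-2,2-diphenyl-1,3-benzodioxol-5-yl]propan-1-ol (syn) | COCOc1cc([C@@H](O)[C@H](OCOC)Cc3c(F)cc(OCc4ccccc4)cc3OCc3ccccc3)cc2OC(c3ccccc3)(c3ccccc3)Oc12 | intermediate
24 | lithium alkoxide of 23, lithiated at C8 (arene carbon between F and OBn) | COCOc1cc([C@@H](O[Li])[C@H](OCOC)Cc3c(F)c([Li])c(OCc4ccccc4)cc3OCc3ccccc3)cc2OC(c3ccccc3)(c3ccccc3)Oc12 | intermediate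
25 | C8/C8a aryne carrying the lithium alkoxide chain of 23 | COCOc1cc([C@@H](O[Li])[C@H](OCOC)CC3=C(OCc4ccccc4)C=C(OCc4ccccc4)C#C3)cc2OC(c3ccccc3)(c3ccccc3)Oc12 | intermediate
26 | 8-lithio analogue of 27 (Li in place of Br) | COCOc1cc([C@H]2Oc3c([Li])c(OCc4ccccc4)cc(OCc4ccccc4)c3C[C@H]2OCOC)cc2OC(c3ccccc3)(c3ccccc3)Oc12 | intermediate
27 | (2R,3R)-5,7-bis(benzyloxy)-8-bromo-3-(methoxymethoxy)-2-[7-(methoxymethoxy)-2,2-diphenyl-1,3-benzodioxol-5-yl]-3,4-dihydro-2H-chromene | COCOc1cc([C@H]2Oc3c(Br)c(OCc4ccccc4)cc(OCc4ccccc4)c3C[C@H]2OCOC)cc2OC(c3ccccc3)(c3ccccc3)Oc12 | intermediate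
28 | (2R,3R)-5,7-bis(benzyloxy)-8-bromo-2-(7-hydroxy-2,2-diphenyl-1,3-benzodioxol-5-yl)-3,4-dihydro-2H-chromen-3-ol | Oc1cc([C@H]2Oc3c(Br)c(OCc4ccccc4)cc(OCc4ccccc4)c3C[C@H]2O)cc2OC(c3ccccc3)(c3ccccc3)Oc12 | intermediate
29 | 3,4,5-tris(benzyloxy)benzoic acid | OC(=O)c1cc(OCc2ccccc2)c(OCc2ccccc2)c(OCc2ccccc2)c1 | starting material
30 | (2R,3R)-5,7-bis(benzyloxy)-8-bromo-2-{2,2-diphenyl-7-[3,4,5-tris(benzyloxy)benzoyloxy]-1,3-benzodioxol-5-yl}-3,4-dihydro-2H-chromen-3-yl 3,4,5-tris(benzyloxy)benzoate | O=C(Oc1cc([C@H]2Oc3c(Br)c(OCc4ccccc4)cc(OCc4ccccc4)c3C[C@H]2OC(=O)c2cc(OCc3ccccc3)c(OCc3ccccc3)c(OCc3ccccc3)c2)cc2OC(c3ccccc3)(c3ccccc3)Oc12)c1cc(OCc2ccccc2)c(OCc2ccccc2)c(OCc2ccccc2)c1 | intermediate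
31 | protected dimer: 30 carrying at C6 the (2R,3R,4S)-3,5,7-tris(benzyloxy)-2-[4-(benzyloxy)phenyl]-6,8-dibromo-3,4-dihydro-2H-chromen-4-yl group (4β→6, 3,4-trans) | O=C(Oc1cc([C@H]2Oc3c(Br)c(OCc6ccccc6)c([C@H]4c5c(OCc6ccccc6)c(Br)c(OCc6ccccc6)c(Br)c5O[C@H](c5ccc(OCc6ccccc6)cc5)[C@@H]4OCc4ccccc4)c(OCc4ccccc4)c3C[C@H]2OC(=O)c2cc(OCc3ccccc3)c(OCc3ccccc3)c(OCc3ccccc3)c2)cc2OC(c3ccccc3)(c3ccccc3)Oc12)c1cc(OCc2ccccc2)c(OCc2ccccc2)c(OCc2ccccc2)c1 | intermediate
32 | epiafzelechin-(4β→6)-epigallocatechin 3,3'-di-O-gallate (CNP0290965.1) | O=C(Oc1cc([C@H]2Oc3cc(O)c([C@H]4c5c(O)cc(O)cc5O[C@H](c5ccc(O)cc5)[C@@H]4O)c(O)c3C[C@H]2OC(=O)c2cc(O)c(O)c(O)c2)cc(O)c1O)c1cc(O)c(O)c(O)c1 | target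

**Totals**

Total step count: 18.
Longest linear sequence: 10 steps (steps 1, 2, 11, 12, 13, 14, 15, 16, 17, 18; the upper-unit branch 1, 2, 3–8, 17, 18 is equally long).

**Three steps most likely to fail**

Step 14 (key step). What may go wrong: metalation at a competing site (ring E next to the methoxymethoxy group, C6–H of ring D, a benzylic CH2); capture of the aryne by a second aryllithium or by the neutral C3 acetal oxygen (five-membered closure); protonation of the C8 carbanion before bromination. Fallback, from 23 back to 27: the ring is closed without metalating the arene, by KN(SiMe3)2, 18-crown-6, THF, 60 °C (displacement of fluoride by the C2 alkoxide; an aryne formed on the way would simply be protonated). This should give (2R,3R)-5,7-bis(benzyloxy)-3-(methoxymethoxy)-2-[7-(methoxymethoxy)-2,2-diphenyl-1,3-benzodioxol-5-yl]-3,4-dihydro-2H-chromene F1. Electrophilic bromination of F1 with NBS in CH2Cl2 at −78 °C, which on 5,7-dialkoxyflavans goes to C8, then returns to 27.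

Step 17. What may go wrong: slow C–C bond formation at the hindered, bromine-deactivated C6 of the esterified nucleophile, so that the cation is lost to elimination or oxygen capture; erosion of facial selectivity at C4. Fallback, from 28 (with 16) back to 31: coupling and esterification change places. TMSOTf-promoted Friedel–Crafts coupling of the unesterified, less hindered diol 28 with 16 should give the dimeric diol (2R,3R)-5,7-bis(benzyloxy)-8-bromo-6-{(2R,3R,4S)-3,5,7-tris(benzyloxy)-2-[4-(benzyloxy)phenyl]-6,8-dibromo-3,4-dihydro-2H-chromen-4-yl}-2-(7-hydroxy-2,2-diphenyl-1,3-benzodioxol-5-yl)-3,4-dihydro-2H-chromen-3-ol F2. Double Steglich esterification of F2 with 29 (DCC, DMAP) then returns to 31.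

Step 13. What may go wrong: poor facial selectivity of the aryl addition if chelation is incomplete, giving syn/anti mixtures, and partial epimerisation of the α-alkoxy aldehyde. Fallback, from 23 (as the diastereomer mixture) back to 23: Dess–Martin oxidation gives the ketone (2R)-3-[2,4-bis(benzyloxy)-6-fluorophenyl]-2-(methoxymethoxy)-1-[7-(methoxymethoxy)-2,2-diphenyl-1,3-benzodioxol-5-yl]propan-1-one F3. Corey–Bakshi–Shibata reduction of F3 ((R)-2-methyl-CBS-oxazaborolidine, BH3·SMe2, aryl as the large group) then sets C1 under reagent control and returns to 23.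

**Further compounds**

F1 | step 14 | (2R,3R)-5,7-bis(benzyloxy)-3-(methoxymethoxy)-2-[7-(methoxymethoxy)-2,2-diphenyl-1,3-benzodioxol-5-yl]-3,4-dihydro-2H-chromene | COCOc1cc([C@H]2Oc3cc(OCc4ccccc4)cc(OCc4ccccc4)c3C[C@H]2OCOC)cc2OC(c3ccccc3)(c3ccccc3)Oc12
F2 | step 17 | (2R,3R)-5,7-bis(benzyloxy)-8-bromo-6-{(2R,3R,4S)-3,5,7-tris(benzyloxy)-2-[4-(benzyloxy)phenyl]-6,8-dibromo-3,4-dihydro-2H-chromen-4-yl}-2-(7-hydroxy-2,2-diphenyl-1,3-benzodioxol-5-yl)-3,4-dihydro-2H-chromen-3-ol | Oc1cc([C@H]2Oc3c(Br)c(OCc6ccccc6)c([C@H]4c5c(OCc6ccccc6)c(Br)c(OCc6ccccc6)c(Br)c5O[C@H](c5ccc(OCc6ccccc6)cc5)[C@@H]4OCc4ccccc4)c(OCc4ccccc4)c3C[C@H]2O)cc2OC(c3ccccc3)(c3ccccc3)Oc12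
F3 | step 13 | (2R)-3-[2,4-bis(benzyloxy)-6-fluorophenyl]-2-(methoxymethoxy)-1-[7-(methoxymethoxy)-2,2-diphenyl-1,3-benzodioxol-5-yl]propan-1-one | COCOc1cc(C(=O)[C@H](OCOC)Cc3c(F)cc(OCc4ccccc4)cc3OCc3ccccc3)cc2OC(c3ccccc3)(c3ccccc3)Oc12
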